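Read the ratio of target to starting material before trusting any curve.

| flask | starting material | gas phase | remark | time |
|---|---|---|---|---|
| epsilon | 28 mM | 1.3 mM (held) | run made earlier |  |
| theta | 44 mM | 1.3 mM (held) | run made earlier |  |
| flask | 20 mM | 1.3 mM (held) |  | 15 min |

| run | time / min | target / % | starting material / % |
|---|---|---|---|
| epsilon | 1.33 | 9.6 | 89.9 |
| epsilon | 2.00 | 14.0 | 85.3 |
| epsilon | 3.00 | 18.9 | 79.7 |
| epsilon | 5.00 | 24.5 | 72.2 |
| epsilon | 8.00 | 27.9 | 65.1 |
| epsilon | 12.0 | 28.2 | 59.0 |
| epsilon | 20.0 | 25.0 | 50.1 |
| theta | 2.50 | 13.3 | 86.4 |
| theta | 5.00 | 21.2 | 77.1 |
| theta | 8.00 | 25.0 | 69.7 |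
| theta | 10.0 | 26.3 | 67.2 |
| theta | 12.0 | 26.5 | 64.0 |
| theta | 15.0 | 25.9 | 60.5 |
| theta | 20.0 | 24.6 | 55.4 |

(readings scatter by 0.3 percentage points)

- at the start none of the gas is dissolved
- reactions considered so far: gas phase <-> dissolved gas; starting material + dissolved gas <-> target; dissolved gas + target -> over-reacted product; dissolved gas -> decomposed reagent

- Friday's: doubling the transfer coefficient of the gas phase, all else as stated
- Monday's: doubling the saturation concentration of gas phase, all else as stated

1. amount of target at 15 min, in percent of the starting material charged
2. the change that raises the amount of target at 15 min, in percent of the starting material charged most ("none" if none brings more than 2 percentage points) (Friday's / Monday's / none)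
3. amount of target at 15 min, in percent of the starting material charged, after Monday's

Target and starting material are counted here as fractions of the starting material charged. In the epsilon run the ratio went from 0.478 at 12.0 min to 0.499 at 20.0 min, while both species fell between those readings.

My first way used the target column by itself. I interpolated the epsilon run to 15 min, took the theta reading there, and drew a straight line in charge down to the flask's 20 mM. I did the same for starting material.

| Run at the asked time | Target | Starting material |
|---|---|---|
| epsilon, interpolated | 27.0 % | 55.7 % |
| theta, read | 25.9 % | 60.5 % |
| flask, extrapolated | 27.5 % | 53.2 % |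

My second way took the ratios of the last readings, 0.499 for epsilon and 0.444 for theta, and carried them along the same line to 0.526. Multiplied by the flask's starting material, that gave 28.0 %. This second way was the one that cheated, since the ratio read in the epsilon run was higher at the last reading than at the one before, and the last readings stand later than the asked time.

So I kept 27.5 % and the tie ratio, my estimate of target over starting material in the flask at the asked time, 0.517.

The forecast, higher than mine, gave 28.5 % (from 26.5 % to 30.5 %), 24 % after Monday's, and none as best change, noting that “target/starting material levels off near 0.5”.

The flask gave 26.8 % and 24.5 % after Monday's. The best change was none: Friday's moved the target by −0.14 percentage points and Monday's by −2.4 points.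

    gas phase ⇌ dissolved gas, rate k1*(csat - [dissolved gas]) (kL = 0.0480 s⁻¹)
    starting material + dissolved gas ⇌ target (K = 510 M⁻¹, k = 4.40 M⁻¹ s⁻¹)
    dissolved gas + target → over-reacted product (k = 0.930 M⁻¹ s⁻¹)
    dissolved gas → decomposed reagent (k = 0.00120 s⁻¹)

At 4.60 min target in the flask fell back 10 times faster than it went on. At 15 min it was made, each step taken net, at 0.704 of the rate at which it was used up. The tie ratio on the 53 % of starting material left gives 27.4 %. On the same flask read at 40 min, with 30 % left, it gives 15.5 %, and the computed target there was 16.3 %.

(Readings and results come from a simulation from invented constants, and the scatter is random.)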